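**Plan**

1. Numbering: rings A/B are the 2,2,5a,7-tetramethyldecahydro-1-benzoxepine (O1, C2 … C9a; OH on C3 and C7, the CH2CH2 bridge on C6); ring C is the cyclohexene.
2. Cuts: first the bond from ring B carbon C6 to the bridge CH2 (sp2–sp3 cross-coupling); then C7–CH3 and the two CH3–C bonds of the side-chain carbinol (methyl organometallic), O1–C2 of ring A (epoxide opening), the ring C–vinyl bond, and the side-chain C=C (cross-metathesis).
3. Enabling feature: C6 lies between the quaternary ring-fusion carbon C5a (no hydrogen) and C7 (oxygenated in the target). A C6 ketone therefore enolizes only toward C7, and with OMe on C7 its enol triflate couples at C6 and delivers the C7 ketone in masked form (an alkylative 1,2-carbonyl transposition).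
4. Forward: ring B is bought as (R)-Wieland–Miescher ketone, whose enone ring is cut open to the C6 ketone plus a three-carbon acid; ring A is closed onto it; ring C comes from 2-allyl-2-methylcyclohexane-1,3-dione; the halves are joined by hydroboration/B-alkyl Suzuki–Miyaura coupling; three methyl groups are added last.
5. Stereochemistry: C5a is purchased; C9a (hydride anti to the angular methyl), C6 (axial protonation, equatorial bridge) and C7 (equatorial attack, axial OH) are relayed from it through the ring B chair; C3 comes from Shi epoxidation; both ring C centres come from one CBS desymmetrization.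

Key step: step 18

Remark: TBS = tert-butyldimethylsilyl, Tf = trifluoromethanesulfonyl; 11, 12 and 18 are drawn as the expected major epimer at a centre that becomes sp2 in the following triflation, so either epimer serves.

**Route**

Step 1
Reactants: 1 (R)-Wieland–Miescher ketone
Product: 2 (4aR,5R)-5-hydroxy-4a-methyl-4,4a,5,6,7,8-hexahydronaphthalen-2(3H)-one
Conditions: NaBH4 (0.3 equiv), EtOH, −10 °C
Reagents that add atoms: none
Why: Chemoselective borohydride reduction of the saturated ketone (the enone carbonyl is deactivated by conjugation); hydride enters anti to the angular methyl, so the new carbinol (future C9a) has OH cis to that methyl and trans to the carbon chain that will become ring A.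

Step 2
Reactants: 2 hydroxy enone
Product: 3 (4aR,5R)-5-(TBSO)-4a-methyl-4,4a,5,6,7,8-hexahydronaphthalen-2(3H)-one
Conditions: TBSOTf, 2,6-lutidine, CH2Cl2, 0 °C
Reagents that add atoms: tert-butyldimethylsilyl trifluoromethanesulfonate, CC(C)(C)[Si](C)(C)OS(=O)(=O)C(F)(F)F
Why: Silyl ether formation; it keeps the hydroxyl from lactonizing with the acid made in step 3.

Step 3
Reactants: 3 silyl ether enone
Product: 4 3-[(1S,2R)-2-(TBSO)-1-methyl-6-oxocyclohexyl]propanoic acid
Conditions: O3, EtOAc, −78 °C; then 30% aq. H2O2, rt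
Reagents that add atoms: ozone, O=[O+][O-]; water, O
Why: Ozonolysis of a cyclic enone with oxidative work-up cleaves the C=C bond and excises the enone α-carbon as formic acid, leaving the C6 ketone and the propanoic acid chain without touching a stereocentre.

Step 4
Reactants: 4 keto acid
Product: 6 (2S,3R)-3-(TBSO)-2-methyl-2-(4-methylpent-3-en-1-yl)cyclohexan-1-one, via phthalimidoyl ester 5 (not isolated)
Conditions: N-hydroxyphthalimide, N,N'-diisopropylcarbodiimide, DMAP (cat.), CH2Cl2, rt; then (2-methylprop-1-en-1-yl)zinc chloride (3 equiv), Ni(acac)2 (10 mol %), 2,2'-bipyridine (10 mol %), THF/DMF, rt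
Reagents that add atoms: (2-methylprop-1-en-1-yl)zinc chloride, CC(C)=C[Zn]Cl
Why: Nickel-catalysed decarboxylative alkenylation of a redox-active ester: single-electron reduction of 5 releases CO2 and a primary radical that is captured by the alkenylnickel species; the hindered ketone and the silyl ether should be inert to the alkenylzinc.

Step 5
Reactants: 6 keto alkene
Product: 7 (2S,3R)-3-(TBSO)-2-{2-[(2R)-3,3-dimethyloxiran-2-yl]ethyl}-2-methylcyclohexan-1-one
Conditions: D-fructose-derived Shi ketone (30 mol %), Oxone (2KHSO5·KHSO4·K2SO4), K2CO3, Bu4NHSO4, MeCN/CH2(OMe)2/aq. Na2B4O7–Na2EDTA buffer, 0 °C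
Reagents that add atoms: potassium peroxymonosulfate, [K+].[O-]S(=O)(=O)OO
Why: Shi asymmetric epoxidation: the chiral dioxirane transfers oxygen to the trisubstituted alkene through the spiro transition state, and reagent control should give the (R)-epoxide whose CH carbon becomes C3.

Step 6
Reactants: 7 epoxy silyl ether
Product: 9 (3R,5aS,9aR)-3-hydroxy-2,2,5a-trimethyl-3,4,5,5a,7,8,9,9a-octahydro-1-benzoxepin-6(2H)-one, via hydroxy epoxide 8 (not isolated)
Conditions: Bu4NF (TBAF), THF, 0 °C to rt; solvent exchange; then camphorsulfonic acid (10 mol %), CH2Cl2, 0 °C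
Reagents that add atoms: none
Why: Fluoride desilylation, then acid-catalysed epoxy-alcohol cyclization: the equatorial hydroxyl attacks the tertiary, cation-stabilizing epoxide carbon in the 7-endo mode, so the epoxide CH becomes C3 with retention and the trans-diequatorial OH/chain pair gives the trans-fused oxepane.

Step 7
Reactants: 9 hydroxy ketone
Product: 10 (3R,5aS,9aR)-3-(TBSO)-2,2,5a-trimethyl-3,4,5,5a,7,8,9,9a-octahydro-1-benzoxepin-6(2H)-one
Conditions: TBSOTf, 2,6-lutidine, CH2Cl2, −78 °C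
Reagents that add atoms: tert-butyldimethylsilyl trifluoromethanesulfonate, CC(C)(C)[Si](C)(C)OS(=O)(=O)C(F)(F)F
Why: Silylation of the hindered secondary alcohol; at low temperature without a trialkylamine the ketone should not be converted into its silyl enol ether.

Step 8
Reactants: 10 ketone
Product: 11 (3R,5aS,7R,9aR)-3-(TBSO)-7-hydroxy-2,2,5a-trimethyl-3,4,5,5a,7,8,9,9a-octahydro-1-benzoxepin-6(2H)-one
Conditions: KN(SiMe3)2, THF, −78 °C; then 2-(phenylsulfonyl)-3-phenyloxaziridine, −78 °C; NH4Cl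
Reagents that add atoms: 2-(phenylsulfonyl)-3-phenyloxaziridine, O=S(=O)(c1ccccc1)N1OC1c1ccccc1
Why: Davis enolate hydroxylation: because C5a is quaternary the ketone can enolize only toward C7, so oxygen enters at C7 alone; attack anti to the axial C5a methyl should favour the equatorial alcohol, a centre that is destroyed in step 10.

Step 9
Reactants: 11 α-hydroxy ketone
Product: 12 (3R,5aS,7R,9aR)-3-(TBSO)-7-methoxy-2,2,5a-trimethyl-3,4,5,5a,7,8,9,9a-octahydro-1-benzoxepin-6(2H)-one
Conditions: MeOTf, 2,6-di-tert-butyl-4-methylpyridine, CH2Cl2, rt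
Reagents that add atoms: methyl trifluoromethanesulfonate, COS(=O)(=O)C(F)(F)F
Why: O-methylation under non-basic conditions avoids α-ketol isomerization; a methyl ether, unlike a silyl ether, cannot migrate to the neighbouring enolate oxygen in step 10.

Step 10
Reactants: 12 α-methoxy ketone
Product: 13 (3R,5aS,9aR)-3-(TBSO)-7-methoxy-2,2,5a-trimethyl-2,3,4,5,5a,8,9,9a-octahydro-1-benzoxepin-6-yl trifluoromethanesulfonate
Conditions: KN(SiMe3)2, THF, −78 °C; then N-(5-chloropyridin-2-yl)bis(trifluoromethanesulfonyl)imide (Comins' reagent), −78 to −40 °C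
Reagents that add atoms: Comins' reagent, O=S(=O)(N(c1ccc(Cl)cn1)S(=O)(=O)C(F)(F)F)C(F)(F)F
Why: Enol triflate formation from the potassium enolate; only C7–H can be removed, so a single tetrasubstituted C6=C7 enol triflate should form.

Step 11
Reactants: 14 2-methylcyclohexane-1,3-dione
Product: 15 2-methyl-2-(prop-2-en-1-yl)cyclohexane-1,3-dione
Conditions: allyl bromide, 1 M aq. NaOH, rt
Reagents that add atoms: allyl bromide, C=CCBr
Why: C-alkylation of the cyclic 1,3-dione enolate with a reactive allylic halide.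

Step 12
Reactants: 15 prochiral dione
Product: 16 (2R,3R)-3-hydroxy-2-methyl-2-(prop-2-en-1-yl)cyclohexan-1-one
Conditions: (S)-2-methyl-CBS-oxazaborolidine (20 mol %), catecholborane, PhNEt2, toluene, −60 °C
Reagents that add atoms: none
Why: CBS desymmetrization of a 2,2-disubstituted 1,3-diketone: with the quaternary carbon as the large group the (S)-catalyst should give the (R)-carbinol, and hydride enters anti to the allyl group, so the carbinol and the quaternary centre are set in one event with OH cis to allyl.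

Step 13
Reactants: 16 ketol
Product: 17 (2R,3R)-3-(TBSO)-2-methyl-2-(prop-2-en-1-yl)cyclohexan-1-one
Conditions: TBSOTf, 2,6-lutidine, CH2Cl2, −78 to 0 °C
Reagents that add atoms: tert-butyldimethylsilyl trifluoromethanesulfonate, CC(C)(C)[Si](C)(C)OS(=O)(=O)C(F)(F)F
Why: Silyl protection of the neopentyl secondary alcohol before the enolate steps.

Step 14
Reactants: 17 ketone
Product: 18 (2R,3R,6R)-3-(TBSO)-2,6-dimethyl-2-(prop-2-en-1-yl)cyclohexan-1-one
Conditions: LiN(i-Pr)2, THF, −78 °C; then MeI, −78 to 0 °C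
Reagents that add atoms: iodomethane, CI
Why: Regiospecific enolate alkylation (only C6 carries α-hydrogens), with methyl expected trans to the allyl group.

Step 15
Reactants: 18 α-methyl ketone
Product: 19 (5R,6R)-5-(TBSO)-2,6-dimethyl-6-(prop-2-en-1-yl)cyclohex-1-en-1-yl trifluoromethanesulfonate
Conditions: KN(SiMe3)2, THF, −78 °C; then Comins' reagent, −78 to 0 °C
Reagents that add atoms: Comins' reagent, O=S(=O)(N(c1ccc(Cl)cn1)S(=O)(=O)C(F)(F)F)C(F)(F)F
Why: Enol triflate formation; the single enolizable position gives the tetrasubstituted triflate that fixes the ring C double bond.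

Step 16
Reactants: 19 allyl enol triflate
Product: 20 methyl (2E)-4-[(1R,6R)-6-(TBSO)-1,3-dimethyl-2-(trifluoromethylsulfonyloxy)cyclohex-2-en-1-yl]but-2-enoate
Conditions: methyl acrylate (5 equiv), second-generation Grubbs catalyst RuCl2(H2IMes)(PCy3)(=CHPh) (5 mol %), CH2Cl2, 40 °C
Reagents that add atoms: methyl acrylate, C=CC(=O)OC
Why: Olefin cross-metathesis of the terminal allyl group with an acrylate, which should give the E-enoate; it is placed after the enolate chemistry and before the vinyl group exists, so neither strong base nor ring-closing metathesis can interfere.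

Step 17
Reactants: 20 enoate triflate
Product: 21 methyl (2E)-4-[(1S,6R)-6-(TBSO)-2-ethenyl-1,3-dimethylcyclohex-2-en-1-yl]but-2-enoate
Conditions: tributyl(vinyl)stannane, Pd(PPh3)4 (10 mol %), CuCl, LiCl, DMSO, 60 °C
Reagents that add atoms: tributyl(vinyl)stannane, C=C[Sn](CCCC)(CCCC)CCCC
Why: Copper-accelerated Stille coupling, the usual answer to tetrasubstituted enol triflates flanked by a quaternary carbon; it installs the vinyl group that becomes the two-carbon bridge.

Step 18
Reactants: 21 ring C diene; 13 ring A/B enol triflate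
Product: 23 methyl (2E)-4-[(1S,6R)-6-(TBSO)-2-{2-[(3R,5aR,9aR)-3-(TBSO)-7-methoxy-2,2,5a-trimethyl-2,3,4,5,5a,8,9,9a-octahydro-1-benzoxepin-6-yl]ethyl}-1,3-dimethylcyclohex-2-en-1-yl]but-2-enoate, via alkyl-9-BBN borane 22 (not isolated)
Conditions: 9-BBN (1.3 equiv), THF, 0 °C to rt; then 13, Pd(dppf)Cl2 (10 mol %), AsPh3 (10 mol %), Cs2CO3 (3 equiv), DMF/THF/H2O, 45 °C
Reagents that add atoms: none
Why: 9-BBN adds anti-Markovnikov to the monosubstituted vinyl group of 21 to give primary borane 22; zerovalent palladium then inserts into the C6–OTf bond of 13, the base-activated borane transfers its primary alkyl group, and reductive elimination forms the C6–CH2 bond. The closest known reaction type is the B-alkyl Suzuki–Miyaura coupling of alkyl-9-BBN reagents with cyclic enol triflates. The step closes no ring and creates no stereocentre; its product is the C6=C7 methyl enol ether, that is the C7 ketone in latent form, from which C6 (step 19) and C7 (step 20) are set by the ring B chair. Site selectivity at ring B needs no control, because C5a is quaternary and 13 is therefore a single regioisomer. Hydroboration must choose the vinyl group over the tetrasubstituted ring alkene and the hindered, electron-poor enoate alkene, which the bulk of 9-BBN secures; the large bite angle of dppf should suppress β-hydride elimination.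

Step 19
Reactants: 23 enol ether
Product: 24 methyl (2E)-4-[(1S,6R)-6-(TBSO)-2-{2-[(3R,5aR,6R,9aR)-3-(TBSO)-2,2,5a-trimethyl-7-oxodecahydro-1-benzoxepin-6-yl]ethyl}-1,3-dimethylcyclohex-2-en-1-yl]but-2-enoate
Conditions: 1 M aq. HCl, THF, 0 °C to rt
Reagents that add atoms: water, O
Why: Enol ether hydrolysis: protonation at C6 along the axial direction anti to the axial C5a methyl, and acid-mediated equilibration through the enol, should both place the bridge equatorial (6R) before the hemiketal loses methanol; TBS ethers and the enoate should survive dilute acid.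

Step 20
Reactants: 24 keto enoate
Product: 27 (3R,5aR,6R,7S,9aR)-3-(TBSO)-6-{2-[(5R,6S)-5-(TBSO)-6-[(2E)-4-hydroxy-4-methylpent-2-en-1-yl]-2,6-dimethylcyclohex-1-en-1-yl]ethyl}-2,2,5a,7-tetramethyldecahydro-1-benzoxepin-7-ol, via hydroxy ester 25 (not isolated), via methyl enone 26 (not isolated)
Conditions: MeMgCl (8 equiv), anhydrous CeCl3 (8 equiv), THF, −78 to 0 °C
Reagents that add atoms: methylmagnesium chloride, C[Mg]Cl
Why: Organocerium 1,2-additions: the axial trajectory at the C7 ketone is blocked by the syn-axial C5a methyl (as in 3,3,5-trimethylcyclohexanone), so methyl should enter equatorially and give the axial 7-OH (7S), while the enoate takes up two methyls by 1,2-addition to give the E-allylic tertiary alcohol; cerium suppresses enolization and conjugate addition.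

Step 21
Reactants: 27 bis-silyl ether
Product: 28 target
Conditions: Bu4NF (6 equiv), THF, 50 °C
Reagents that add atoms: none
Why: Fluoride cleavage of the two hindered secondary silyl ethers; the tertiary and allylic alcohols are stable to fluoride.

**Compound list**

1 | (8aR)-8a-methyl-3,4,8,8a-tetrahydronaphthalene-1,6(2H,7H)-dione, (R)-Wieland–Miescher ketone | C[C@@]12CCC(=O)C=C1CCCC2=O | starting material
2 | (4aR,5R)-5-hydroxy-4a-methyl-4,4a,5,6,7,8-hexahydronaphthalen-2(3H)-one | C[C@@]12CCC(=O)C=C1CCC[C@H]2O | intermediate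
3 | (4aR,5R)-5-(tert-butyldimethylsilyloxy)-4a-methyl-4,4a,5,6,7,8-hexahydronaphthalen-2(3H)-one | C[C@@]12CCC(=O)C=C1CCC[C@H]2O[Si](C)(C)C(C)(C)C | intermediate
4 | 3-[(1S,2R)-2-(tert-butyldimethylsilyloxy)-1-methyl-6-oxocyclohexyl]propanoic acid | C[C@@]1(CCC(=O)O)C(=O)CCC[C@H]1O[Si](C)(C)C(C)(C)C | intermediate
5 | 1,3-dioxoisoindolin-2-yl 3-[(1S,2R)-2-(tert-butyldimethylsilyloxy)-1-methyl-6-oxocyclohexyl]propanoate | C[C@@]1(CCC(=O)ON2C(=O)c3ccccc3C2=O)C(=O)CCC[C@H]1O[Si](C)(C)C(C)(C)C | intermediate (not isolated)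
6 | (2S,3R)-3-(tert-butyldimethylsilyloxy)-2-methyl-2-(4-methylpent-3-en-1-yl)cyclohexan-1-one | C[C@@]1(CCC=C(C)C)C(=O)CCC[C@H]1O[Si](C)(C)C(C)(C)C | intermediate
7 | (2S,3R)-3-(tert-butyldimethylsilyloxy)-2-{2-[(2R)-3,3-dimethyloxiran-2-yl]ethyl}-2-methylcyclohexan-1-one | C[C@@]1(CC[C@H]2OC2(C)C)C(=O)CCC[C@H]1O[Si](C)(C)C(C)(C)C | intermediate
8 | (2S,3R)-2-{2-[(2R)-3,3-dimethyloxiran-2-yl]ethyl}-3-hydroxy-2-methylcyclohexan-1-one | C[C@@]1(CC[C@H]2OC2(C)C)C(=O)CCC[C@H]1O | intermediate (not isolated)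
9 | (3R,5aS,9aR)-3-hydroxy-2,2,5a-trimethyl-3,4,5,5a,7,8,9,9a-octahydro-1-benzoxepin-6(2H)-one, trans-fused | O=C1[C@@]2(C)CC[C@@H](O)C(C)(C)O[C@@H]2CCC1 | intermediate
10 | (3R,5aS,9aR)-3-(tert-butyldimethylsilyloxy)-2,2,5a-trimethyl-3,4,5,5a,7,8,9,9a-octahydro-1-benzoxepin-6(2H)-one | O=C1[C@@]2(C)CC[C@@H](O[Si](C)(C)C(C)(C)C)C(C)(C)O[C@@H]2CCC1 | intermediate
11 | (3R,5aS,7R,9aR)-3-(tert-butyldimethylsilyloxy)-7-hydroxy-2,2,5a-trimethyl-3,4,5,5a,7,8,9,9a-octahydro-1-benzoxepin-6(2H)-one | O=C1[C@@]2(C)CC[C@@H](O[Si](C)(C)C(C)(C)C)C(C)(C)O[C@@H]2CC[C@H]1O | intermediate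
12 | (3R,5aS,7R,9aR)-3-(tert-butyldimethylsilyloxy)-7-methoxy-2,2,5a-trimethyl-3,4,5,5a,7,8,9,9a-octahydro-1-benzoxepin-6(2H)-one | O=C1[C@@]2(C)CC[C@@H](O[Si](C)(C)C(C)(C)C)C(C)(C)O[C@@H]2CC[C@H]1OC | intermediate
13 | (3R,5aS,9aR)-3-(tert-butyldimethylsilyloxy)-7-methoxy-2,2,5a-trimethyl-2,3,4,5,5a,8,9,9a-octahydro-1-benzoxepin-6-yl trifluoromethanesulfonate | COC1=C(OS(=O)(=O)C(F)(F)F)[C@@]2(C)CC[C@@H](O[Si](C)(C)C(C)(C)C)C(C)(C)O[C@@H]2CC1 | intermediate
14 | 2-methylcyclohexane-1,3-dione | CC1C(=O)CCCC1=O | starting material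
15 | 2-methyl-2-(prop-2-en-1-yl)cyclohexane-1,3-dione | C=CCC1(C)C(=O)CCCC1=O | intermediate
16 | (2R,3R)-3-hydroxy-2-methyl-2-(prop-2-en-1-yl)cyclohexan-1-one, OH cis to allyl | O=C1[C@](C)(CC=C)[C@H](O)CCC1 | intermediate
17 | (2R,3R)-3-(tert-butyldimethylsilyloxy)-2-methyl-2-(prop-2-en-1-yl)cyclohexan-1-one | O=C1[C@](C)(CC=C)[C@H](O[Si](C)(C)C(C)(C)C)CCC1 | intermediate
18 | (2R,3R,6R)-3-(tert-butyldimethylsilyloxy)-2,6-dimethyl-2-(prop-2-en-1-yl)cyclohexan-1-one | O=C1[C@](C)(CC=C)[C@H](O[Si](C)(C)C(C)(C)C)CC[C@H]1C | intermediate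
19 | (5R,6R)-5-(tert-butyldimethylsilyloxy)-2,6-dimethyl-6-(prop-2-en-1-yl)cyclohex-1-en-1-yl trifluoromethanesulfonate | CC1=C(OS(=O)(=O)C(F)(F)F)[C@](C)(CC=C)[C@H](O[Si](C)(C)C(C)(C)C)CC1 | intermediate
20 | methyl (2E)-4-[(1R,6R)-6-(tert-butyldimethylsilyloxy)-1,3-dimethyl-2-(trifluoromethylsulfonyloxy)cyclohex-2-en-1-yl]but-2-enoate | CC1=C(OS(=O)(=O)C(F)(F)F)[C@](C)(C/C=C/C(=O)OC)[C@H](O[Si](C)(C)C(C)(C)C)CC1 | intermediate
21 | methyl (2E)-4-[(1S,6R)-6-(tert-butyldimethylsilyloxy)-2-ethenyl-1,3-dimethylcyclohex-2-en-1-yl]but-2-enoate | CC1=C(C=C)[C@](C)(C/C=C/C(=O)OC)[C@H](O[Si](C)(C)C(C)(C)C)CC1 | intermediate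
22 | methyl (2E)-4-[(1S,6R)-2-[2-(9-borabicyclo[3.3.1]nonan-9-yl)ethyl]-6-(tert-butyldimethylsilyloxy)-1,3-dimethylcyclohex-2-en-1-yl]but-2-enoate | CC1=C(CCB2C3CCCC2CCC3)[C@](C)(C/C=C/C(=O)OC)[C@H](O[Si](C)(C)C(C)(C)C)CC1 | intermediate (not isolated)
23 | methyl (2E)-4-[(1S,6R)-6-(tert-butyldimethylsilyloxy)-2-{2-[(3R,5aR,9aR)-3-(tert-butyldimethylsilyloxy)-7-methoxy-2,2,5a-trimethyl-2,3,4,5,5a,8,9,9a-octahydro-1-benzoxepin-6-yl]ethyl}-1,3-dimethylcyclohex-2-en-1-yl]but-2-enoate | COC1=C(CCC2=C(C)CC[C@@H](O[Si](C)(C)C(C)(C)C)[C@@]2(C)C/C=C/C(=O)OC)[C@@]3(C)CC[C@@H](O[Si](C)(C)C(C)(C)C)C(C)(C)O[C@@H]3CC1 | intermediate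
24 | methyl (2E)-4-[(1S,6R)-6-(tert-butyldimethylsilyloxy)-2-{2-[(3R,5aR,6R,9aR)-3-(tert-butyldimethylsilyloxy)-2,2,5a-trimethyl-7-oxodecahydro-1-benzoxepin-6-yl]ethyl}-1,3-dimethylcyclohex-2-en-1-yl]but-2-enoate | CC1=C(CC[C@@H]2[C@@]3(C)CC[C@@H](O[Si](C)(C)C(C)(C)C)C(C)(C)O[C@@H]3CCC2=O)[C@](C)(C/C=C/C(=O)OC)[C@H](O[Si](C)(C)C(C)(C)C)CC1 | intermediate
25 | methyl (2E)-4-[(1S,6R)-6-(tert-butyldimethylsilyloxy)-2-{2-[(3R,5aR,6R,7S,9aR)-3-(tert-butyldimethylsilyloxy)-7-hydroxy-2,2,5a,7-tetramethyldecahydro-1-benzoxepin-6-yl]ethyl}-1,3-dimethylcyclohex-2-en-1-yl]but-2-enoate | CC1=C(CC[C@@H]2[C@@]3(C)CC[C@@H](O[Si](C)(C)C(C)(C)C)C(C)(C)O[C@@H]3CC[C@]2(C)O)[C@](C)(C/C=C/C(=O)OC)[C@H](O[Si](C)(C)C(C)(C)C)CC1 | intermediate (not isolated)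
26 | (3E)-5-[(1S,6R)-6-(tert-butyldimethylsilyloxy)-2-{2-[(3R,5aR,6R,7S,9aR)-3-(tert-butyldimethylsilyloxy)-7-hydroxy-2,2,5a,7-tetramethyldecahydro-1-benzoxepin-6-yl]ethyl}-1,3-dimethylcyclohex-2-en-1-yl]pent-3-en-2-one | CC1=C(CC[C@@H]2[C@@]3(C)CC[C@@H](O[Si](C)(C)C(C)(C)C)C(C)(C)O[C@@H]3CC[C@]2(C)O)[C@](C)(C/C=C/C(C)=O)[C@H](O[Si](C)(C)C(C)(C)C)CC1 | intermediate (not isolated)
27 | (3R,5aR,6R,7S,9aR)-3-(tert-butyldimethylsilyloxy)-6-{2-[(5R,6S)-5-(tert-butyldimethylsilyloxy)-6-[(2E)-4-hydroxy-4-methylpent-2-en-1-yl]-2,6-dimethylcyclohex-1-en-1-yl]ethyl}-2,2,5a,7-tetramethyldecahydro-1-benzoxepin-7-ol | CC1=C(CC[C@@H]2[C@@]3(C)CC[C@@H](O[Si](C)(C)C(C)(C)C)C(C)(C)O[C@@H]3CC[C@]2(C)O)[C@](C)(C/C=C/C(C)(C)O)[C@H](O[Si](C)(C)C(C)(C)C)CC1 | intermediate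
28 | (3R,5aR,6R,7S,9aR)-6-{2-[(5R,6S)-5-hydroxy-6-[(2E)-4-hydroxy-4-methylpent-2-en-1-yl]-2,6-dimethylcyclohex-1-en-1-yl]ethyl}-2,2,5a,7-tetramethyldecahydro-1-benzoxepine-3,7-diol | CC1=C(CC[C@@H]2[C@@]3(C)CC[C@@H](O)C(C)(C)O[C@@H]3CC[C@]2(C)O)[C@](C)(C/C=C/C(C)(C)O)[C@H](O)CC1 | target

**Step count and risks**

Total step count: 21. Longest linear sequence: 14 (steps 1–10, then 18–21).

Steps most likely to fail:

Step 18. Oxidative addition and transmetalation at the congested, electron-rich C6 triflate may be slow, so that protodeboronation of the borane or β-hydride elimination takes over. The fallback is a nickel-catalysed reductive cross-electrophile coupling, in which an alkyl radical is captured at nickel and no boronate has to reach the hindered vinyl metal. It sets out from 21: hydroboration with 9-BBN to 22 followed by iodination (I2, NaOMe, 0 °C) would give methyl (2E)-4-[(1S,6R)-6-(tert-butyldimethylsilyloxy)-2-(2-iodoethyl)-1,3-dimethylcyclohex-2-en-1-yl]but-2-enoate F1. With triflate 13, NiBr2(dme), 2,2'-bipyridine and zinc dust in N,N-dimethylacetamide this should give 23, where the route is rejoined.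

Step 6. The hydroxyl may attack the secondary epoxide carbon instead (6-exo opening to a tetrahydropyran, with inversion at the future C3), or the ketone oxygen may take part. The fallback removes the secondary carbon as an electrophile before ring closure and closes ring A by Markovnikov oxymercuration. It sets out from 7: silyl triflate/amidine isomerization of the epoxide (Me3SiOTf, DBU, toluene) would give (2S,3R)-3-(tert-butyldimethylsilyloxy)-2-methyl-2-[(3R)-4-methyl-3-(trimethylsilyloxy)pent-4-en-1-yl]cyclohexan-1-one F2. Bu4NF would remove both silyl groups to give (2S,3R)-3-hydroxy-2-[(3R)-3-hydroxy-4-methylpent-4-en-1-yl]-2-methylcyclohexan-1-one F3. Hg(OCOCF3)2 in CH2Cl2 should then close the oxepane at the only carbon open to attack, giving {[(3R,5aS,9aR)-3-hydroxy-2,5a-dimethyl-6-oxodecahydro-1-benzoxepin-2-yl]methyl}mercury trifluoroacetate F4. Bu3SnH would reduce the C–Hg bond to the second C2 methyl and return the route to 9.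

Step 12. The catalyst may discriminate poorly between the enantiotopic carbonyls or between the two faces, or reduction may run on to the diol. The fallback is a baker's yeast desymmetrization, which gives the opposite ketol reliably, followed by an exchange of the roles of the two oxygenated carbons. It sets out from 15: yeast reduction would give (2S,3S)-3-hydroxy-2-methyl-2-(prop-2-en-1-yl)cyclohexan-1-one F5, and acetylation would give (1S,2S)-2-methyl-3-oxo-2-(prop-2-en-1-yl)cyclohexyl acetate F6. NaBH4 reduction anti to the allyl group would give (1S,3R)-3-hydroxy-2-methyl-2-(prop-2-en-1-yl)cyclohexyl acetate with both oxygens cis to allyl F7. Silylation would give (1S,3R)-3-(tert-butyldimethylsilyloxy)-2-methyl-2-(prop-2-en-1-yl)cyclohexyl acetate F8, and K2CO3/MeOH would give (1S,3R)-3-(tert-butyldimethylsilyloxy)-2-methyl-2-(prop-2-en-1-yl)cyclohexan-1-ol F9. Dess–Martin oxidation then returns the route to 17.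

**Further compounds**

F1 | step 18 | methyl (2E)-4-[(1S,6R)-6-(tert-butyldimethylsilyloxy)-2-(2-iodoethyl)-1,3-dimethylcyclohex-2-en-1-yl]but-2-enoate | CC1=C(CCI)[C@](C)(C/C=C/C(=O)OC)[C@H](O[Si](C)(C)C(C)(C)C)CC1
F2 | step 6 | (2S,3R)-3-(tert-butyldimethylsilyloxy)-2-methyl-2-[(3R)-4-methyl-3-(trimethylsilyloxy)pent-4-en-1-yl]cyclohexan-1-one | C[C@@]1(CC[C@@H](O[Si](C)(C)C)C(C)=C)C(=O)CCC[C@H]1O[Si](C)(C)C(C)(C)C
F3 | step 6 | (2S,3R)-3-hydroxy-2-[(3R)-3-hydroxy-4-methylpent-4-en-1-yl]-2-methylcyclohexan-1-one | C[C@@]1(CC[C@@H](O)C(C)=C)C(=O)CCC[C@H]1O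
F4 | step 6 | {[(3R,5aS,9aR)-3-hydroxy-2,5a-dimethyl-6-oxodecahydro-1-benzoxepin-2-yl]methyl}mercury trifluoroacetate (C2 epimers) | O=C1[C@@]2(C)CC[C@@H](O)C(C)(C[Hg]OC(=O)C(F)(F)F)O[C@@H]2CCC1
F5 | step 12 | (2S,3S)-3-hydroxy-2-methyl-2-(prop-2-en-1-yl)cyclohexan-1-one | O=C1[C@@](C)(CC=C)[C@@H](O)CCC1
F6 | step 12 | (1S,2S)-2-methyl-3-oxo-2-(prop-2-en-1-yl)cyclohexyl acetate | O=C1[C@@](C)(CC=C)[C@@H](OC(C)=O)CCC1
F7 | step 12 | (1S,3R)-3-hydroxy-2-methyl-2-(prop-2-en-1-yl)cyclohexyl acetate, both oxygens cis to allyl | O[C@H]1[C@@](C)(CC=C)[C@@H](OC(C)=O)CCC1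
F8 | step 12 | (1S,3R)-3-(tert-butyldimethylsilyloxy)-2-methyl-2-(prop-2-en-1-yl)cyclohexyl acetate, both oxygens cis to allyl | CC(C)(C)[Si](C)(C)O[C@H]1[C@@](C)(CC=C)[C@@H](OC(C)=O)CCC1
F9 | step 12 | (1S,3R)-3-(tert-butyldimethylsilyloxy)-2-methyl-2-(prop-2-en-1-yl)cyclohexan-1-ol, both oxygens cis to allyl | CC(C)(C)[Si](C)(C)O[C@H]1[C@@](C)(CC=C)[C@@H](O)CCC1
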